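**Retrosynthetic overview** (octahydroazulene numbering of the target: C3 carbinol with isopropyl, C3a, C4 ester carbinol, C5, C6 with methyl, C7, C8, C8a with methyl)
1. Last disconnections: the salicylate C4–O acyl bond (alkoxide plus 2,2-dimethyl-1,3-benzodioxin-4-one) and a silyl ether on the C3 tertiary hydroxyl.
2. Seven-membered ring: the homoallylic carbinol array O–C4–C5–C6(CH3)=C7 is the retron of an allylboration. C6–C7 and C4–C5 are made together by a Suzuki–Miyaura coupling/allylboration domino of 2-bromopropene with a cyclopentane carrying a CH2CH(Bpin)2 arm on C8a and a formyl group on C3a.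
3. That cyclopentane comes from 3-methylcyclopent-2-en-1-one: catalytic enantioselective conjugate addition of a 1-silylvinyl group (sets C8a) with formaldehyde trapping of the enolate (C3a), protodesilylation, isopropyl addition (C3), 1,1-diboration of the vinyl group and oxidation to the aldehyde.
4. Ring order: the five-membered ring is bought; the seven-membered ring is closed last, in the key step.

Key step: step 7

Assumption: for the chiral ligands of steps 1 and 7 the antipode that gives the drawn configuration is used (both antipodes of each ligand class are accessible), and 2,2-dimethyl-4H-1,3-benzodioxin-4-one is taken as commercial.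

**Step 1**
Reactants: 1 3-methylcyclopent-2-en-1-one; 2 ethynyltrimethylsilane; 3 formaldehyde (monomer, from paraformaldehyde)
Product: 6 (2S,3S)-2-(hydroxymethyl)-3-methyl-3-[1-(trimethylsilyl)ethenyl]cyclopentan-1-one, via vinylalane 4 (not isolated), via aluminium enolate 5 (not isolated)
Conditions: 2, i-Bu2AlH, hexanes/THF, 55 °C; then 1, Cu(OTf)2 (cat.), chiral sulfonate-bearing imidazolinium salt (N-heterocyclic carbene precursor, cat.), THF, −30 °C; then 3 (gas), −78 → −30 °C; aq. potassium sodium tartrate
Reagents that add atoms: ethynyltrimethylsilane C#C[Si](C)(C)C; formaldehyde C=O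
Why: Copper–carbene-catalysed enantioselective conjugate addition of a silicon-substituted vinylaluminium (from hydroalumination of the silylalkyne) to a β-methyl cyclic enone is a known way to vinyl-bearing quaternary carbons, so the catalyst should set C3, and the regiodefined aluminium enolate should then undergo aldol addition to formaldehyde anti to the bulky 1-silylvinyl group, which sets C2 with the hydroxymethyl cis to the methyl.

**Step 2**
Reactants: 6 (2S,3S)-2-(hydroxymethyl)-3-methyl-3-[1-(trimethylsilyl)ethenyl]cyclopentan-1-one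
Product: 7 (2S,3R)-3-ethenyl-2-(hydroxymethyl)-3-methylcyclopentan-1-one
Conditions: CF3CO2H, CH2Cl2, 0 → 22 °C; then NaHCO3 (aq), MeOH
Reagents that add atoms: none
Why: Acid-mediated protodesilylation of the 1-silylvinyl group is the established way to unveil the vinyl group of such conjugate adducts, and it should leave both stereocentres untouched because the C2–H lies between the carbonyl and a quaternary carbon and enolises slowly.

**Step 3**
Reactants: 7 (2S,3R)-3-ethenyl-2-(hydroxymethyl)-3-methylcyclopentan-1-one; 8 isopropylmagnesium chloride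
Product: 9 (1R,2S,3R)-3-ethenyl-2-(hydroxymethyl)-3-methyl-1-(propan-2-yl)cyclopentan-1-ol
Conditions: 8 (3 equiv), CeCl3 (anhydrous, 3 equiv), THF, −78 → 0 °C; NH4Cl (aq)
Reagents that add atoms: isopropylmagnesium chloride CC(C)[Mg]Cl
Why: Organocerium 1,2-addition should suppress enolisation and reduction, and the nucleophile should enter the cyclopentanone anti to the adjacent C2 oxymethyl substituent, which gives the tertiary alcohol with the hydroxyl cis to that substituent and to the ring methyl.

**Step 4**
Reactants: 9 (1R,2S,3R)-3-ethenyl-2-(hydroxymethyl)-3-methyl-1-(propan-2-yl)cyclopentan-1-ol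
Product: 10 triethyl{[(1R,2S,3R)-3-ethenyl-3-methyl-1-(propan-2-yl)-2-{[(triethylsilyl)oxy]methyl}cyclopentyl]oxy}silane
Conditions: Et3SiOTf (2.5 equiv), 2,6-lutidine, CH2Cl2, −78 → 22 °C
Reagents that add atoms: triethylsilyl trifluoromethanesulfonate CC[Si](CC)(CC)OS(=O)(=O)C(F)(F)F
Why: Silyl triflate with a hindered pyridine base is the standard silylation for hindered tertiary as well as primary hydroxyls, and no stereocentre is involved.

**Step 5**
Reactants: 10 triethyl{[(1R,2S,3R)-3-ethenyl-3-methyl-1-(propan-2-yl)-2-{[(triethylsilyl)oxy]methyl}cyclopentyl]oxy}silane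
Product: 11 2,2'-{2-[(1S,2S,3R)-1-methyl-3-(propan-2-yl)-3-[(triethylsilyl)oxy]-2-{[(triethylsilyl)oxy]methyl}cyclopentyl]ethane-1,1-diyl}bis(4,4,5,5-tetramethyl-1,3,2-dioxaborolane)
Conditions: B2pin2, NiCl2(DME) (cat.), Cy-Xantphos (cat.), LiOMe (cat.), DMA, 25–40 °C
Reagents that add atoms: bis(pinacolato)diboron CC1(C)OB(OC1(C)C)B1OC(C)(C)C(C)(C)O1
Why: Nickel-catalysed 1,1-diboration of terminal alkenes (borylnickelation, β-hydride elimination, reinsertion next to boron, borylation) should turn the vinyl group into the geminal bis(boronate) without creating or touching a stereocentre.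

**Step 6**
Reactants: 11 the geminal bis(boronate) bis(silyl ether)
Product: 12 (1R,2S,5R)-2-[2,2-bis(4,4,5,5-tetramethyl-1,3,2-dioxaborolan-2-yl)ethyl]-2-methyl-5-(propan-2-yl)-5-[(triethylsilyl)oxy]cyclopentane-1-carbaldehyde
Conditions: (COCl)2, DMSO, CH2Cl2, −78 → −40 °C; then Et3N, −78 → 0 °C
Reagents that add atoms: none
Why: Swern conditions are known to oxidise primary triethylsilyl ethers directly to aldehydes while tertiary silyl ethers and pinacol boronates survive, and the aldehyde α-carbon is already in its more stable configuration (formyl trans to the isopropyl group and to the bis(boryl)ethyl arm).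

**Step 7**
Reactants: 12 (1R,2S,5R)-2-[2,2-bis(4,4,5,5-tetramethyl-1,3,2-dioxaborolan-2-yl)ethyl]-2-methyl-5-(propan-2-yl)-5-[(triethylsilyl)oxy]cyclopentane-1-carbaldehyde; 13 2-bromopropene
Product: 15 (3R,3aS,4S,8aR)-6,8a-dimethyl-3-(propan-2-yl)-3-[(triethylsilyl)oxy]-1,2,3,3a,4,5,8,8a-octahydroazulen-4-ol, via allylboronate 14 (not isolated)
Conditions: 13 (1.5 equiv), Pd(OAc)2 (5 mol%), TADDOL-derived phosphoramidite ligand (10 mol%), KOH (aq), 1,4-dioxane, 22 °C, 0.01 M; then NH4Cl (aq) to pH 8, 40 °C
Reagents that add atoms: 2-bromopropene CC(Br)=C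
Why: Proposed new method: oxidative addition of 13 to zerovalent palladium, hydroxide-assisted transmetalation of one of the two geminal boryl groups of 12 (the second boron accelerates this step and the mono-boronate formed does not couple again) and reductive elimination form the C6–C7 bond and give the α-substituted allyl pinacolboronate 14, whose boron then binds the aldehyde oxygen so that the allyl CH2 terminus adds to the carbonyl carbon through a closed six-membered transition state, forming C4–C5 and shifting the double bond to C6=C7. The closest known reaction types are the room-temperature Suzuki–Miyaura coupling of 1,1-bis(boronates) with vinyl bromides, including its ligand-controlled boron-group-selective version, and the allylboration of aldehydes by α-substituted allyl pinacolboronates; new is running them as a domino on a substrate whose aldehyde is tethered to the boron-bearing carbon, so that the allylboration is the ring closure. The seven-membered ring closes by 7-exo-trig attack on the aldehyde with the allyl unit taken into the ring, through a boat-like bicyclo[3.2.2]-type transition state in which the C8–C8a–C3a tether bridges the boron-bearing carbon and the carbonyl carbon, and this also forces the Z-alkene. The new stereocentre C4 is fixed by 1,4-transfer of chirality from the boron-bearing carbon of 14 through this bridged transition state (S at that carbon can only give 4S), and that carbon is set by the chiral palladium ligand, which selects one of the two diastereotopic boryl groups. The step needs site selectivity of the allyl transfer (C5 and not C7 must attack), secured because allyl pinacolboronates do not undergo 1,3-boron shift at these temperatures, and it needs an aldehyde that survives aqueous base, secured by the two quaternary carbons flanking its α-carbon and by the silyl ether on the β-oxygen, while high dilution suppresses intermolecular allylboration.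

**Step 8**
Reactants: 15 (3R,3aS,4S,8aR)-6,8a-dimethyl-3-(propan-2-yl)-3-[(triethylsilyl)oxy]-1,2,3,3a,4,5,8,8a-octahydroazulen-4-ol; 16 2,2-dimethyl-4H-1,3-benzodioxin-4-one
Product: 17 (3R,3aS,4S,8aR)-6,8a-dimethyl-3-(propan-2-yl)-3-[(triethylsilyl)oxy]-1,2,3,3a,4,5,8,8a-octahydroazulen-4-yl 2-hydroxybenzoate
Conditions: NaN(SiMe3)2, THF, 0 °C; then 16, 0 → 22 °C; NH4Cl (aq)
Reagents that add atoms: 2,2-dimethyl-4H-1,3-benzodioxin-4-one CC1(C)OC(=O)c2ccccc2O1
Why: Alkoxide opening of a 1,3-benzodioxin-4-one at its carbonyl with loss of acetone is an established transesterification that gives salicylate esters with the phenol free, and C4 keeps its configuration because its C–O bond is not broken.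

**Step 9**
Reactants: 17 (3R,3aS,4S,8aR)-6,8a-dimethyl-3-(propan-2-yl)-3-[(triethylsilyl)oxy]-1,2,3,3a,4,5,8,8a-octahydroazulen-4-yl 2-hydroxybenzoate
Product: 18 (3R,3aS,4S,8aR)-3-hydroxy-6,8a-dimethyl-3-(propan-2-yl)-1,2,3,3a,4,5,8,8a-octahydroazulen-4-yl 2-hydroxybenzoate (target)
Conditions: HF·pyridine, THF/pyridine, 0 → 22 °C
Reagents that add atoms: none
Why: Fluoride-mediated cleavage of the tertiary triethylsilyl ether under buffered conditions should leave the ester, the phenol and the trisubstituted alkene untouched.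

**Compound list**
1 | 3-methylcyclopent-2-en-1-one | CC1=CC(=O)CC1 | starting material
2 | ethynyltrimethylsilane | C#C[Si](C)(C)C | starting material
3 | formaldehyde (monomer, generated from paraformaldehyde) | C=O | starting material
4 | bis(2-methylpropyl)[1-(trimethylsilyl)ethenyl]aluminium | C=C([Si](C)(C)C)[Al](CC(C)C)CC(C)C | intermediate
5 | bis(2-methylpropyl)aluminium (3S)-3-methyl-3-[1-(trimethylsilyl)ethenyl]cyclopent-1-en-1-olate | C=C([Si](C)(C)C)[C@@]1(C)CCC(O[Al](CC(C)C)CC(C)C)=C1 | intermediate
6 | (2S,3S)-2-(hydroxymethyl)-3-methyl-3-[1-(trimethylsilyl)ethenyl]cyclopentan-1-one | C=C([Si](C)(C)C)[C@@]1(C)CCC(=O)[C@@H]1CO | intermediate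
7 | (2S,3R)-3-ethenyl-2-(hydroxymethyl)-3-methylcyclopentan-1-one | C=C[C@@]1(C)CCC(=O)[C@@H]1CO | intermediate
8 | isopropylmagnesium chloride | CC(C)[Mg]Cl | starting material
9 | (1R,2S,3R)-3-ethenyl-2-(hydroxymethyl)-3-methyl-1-(propan-2-yl)cyclopentan-1-ol | C=C[C@@]1(C)CC[C@@](O)(C(C)C)[C@@H]1CO | intermediate
10 | triethyl{[(1R,2S,3R)-3-ethenyl-3-methyl-1-(propan-2-yl)-2-{[(triethylsilyl)oxy]methyl}cyclopentyl]oxy}silane | C=C[C@@]1(C)CC[C@@](O[Si](CC)(CC)CC)(C(C)C)[C@@H]1CO[Si](CC)(CC)CC | intermediate
11 | 2,2'-{2-[(1S,2S,3R)-1-methyl-3-(propan-2-yl)-3-[(triethylsilyl)oxy]-2-{[(triethylsilyl)oxy]methyl}cyclopentyl]ethane-1,1-diyl}bis(4,4,5,5-tetramethyl-1,3,2-dioxaborolane) | CC1(C)OB(OC1(C)C)C(B1OC(C)(C)C(C)(C)O1)C[C@@]2(C)CC[C@@](O[Si](CC)(CC)CC)(C(C)C)[C@@H]2CO[Si](CC)(CC)CC | intermediate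
12 | (1R,2S,5R)-2-[2,2-bis(4,4,5,5-tetramethyl-1,3,2-dioxaborolan-2-yl)ethyl]-2-methyl-5-(propan-2-yl)-5-[(triethylsilyl)oxy]cyclopentane-1-carbaldehyde | CC1(C)OB(OC1(C)C)C(B1OC(C)(C)C(C)(C)O1)C[C@@]2(C)CC[C@@](O[Si](CC)(CC)CC)(C(C)C)[C@@H]2C=O | intermediate
13 | 2-bromopropene | CC(Br)=C | starting material
14 | (1R,2R,5R)-2-methyl-2-[(2S)-3-methyl-2-(4,4,5,5-tetramethyl-1,3,2-dioxaborolan-2-yl)but-3-en-1-yl]-5-(propan-2-yl)-5-[(triethylsilyl)oxy]cyclopentane-1-carbaldehyde | C=C(C)[C@@H](B1OC(C)(C)C(C)(C)O1)C[C@@]2(C)CC[C@@](O[Si](CC)(CC)CC)(C(C)C)[C@@H]2C=O | intermediate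
15 | (3R,3aS,4S,8aR)-6,8a-dimethyl-3-(propan-2-yl)-3-[(triethylsilyl)oxy]-1,2,3,3a,4,5,8,8a-octahydroazulen-4-ol | CC1=CC[C@@]2(C)CC[C@@](O[Si](CC)(CC)CC)(C(C)C)[C@@H]2[C@@H](O)C1 | intermediate
16 | 2,2-dimethyl-4H-1,3-benzodioxin-4-one | CC1(C)OC(=O)c2ccccc2O1 | starting material
17 | (3R,3aS,4S,8aR)-6,8a-dimethyl-3-(propan-2-yl)-3-[(triethylsilyl)oxy]-1,2,3,3a,4,5,8,8a-octahydroazulen-4-yl 2-hydroxybenzoate | CC1=CC[C@@]2(C)CC[C@@](O[Si](CC)(CC)CC)(C(C)C)[C@@H]2[C@@H](OC(=O)c2ccccc2O)C1 | intermediate
18 | (3R,3aS,4S,8aR)-3-hydroxy-6,8a-dimethyl-3-(propan-2-yl)-1,2,3,3a,4,5,8,8a-octahydroazulen-4-yl 2-hydroxybenzoate | CC1=CC[C@@]2(C)CC[C@@](O)(C(C)C)[C@@H]2[C@@H](OC(=O)c2ccccc2O)C1 | target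

**Totals**
Total step count: 9. Longest linear sequence: 9 steps (1 → 18).

**Steps most likely to fail**

1. Step 7 (proposed new method). The bridged intramolecular allyl transfer may be slower than intermolecular allylboration or protodeboronation of the allylboronate. The ligand may also discriminate poorly between the two diastereotopic boryl groups, which would erode the configuration at C4. Base-induced β-elimination of the silyloxy group is a further loss channel. The fallback uses known chemistry and closes the ring by olefin metathesis instead of allyl transfer. Setting out from 10, hydroboration–oxidation of the vinyl group (9-BBN; NaOH, H2O2) would give primary alcohol F1, Dess–Martin oxidation would give aldehyde F2, and Wittig methylenation (Ph3P=CH2) would give allyl compound F3. Swern oxidative desilylation of the primary silyl ether would then give aldehyde F4, and reagent-controlled methallylboration with B-methallyldiisopinocampheylborane (antipode chosen for the 4S carbinol) would give dienol F5. Ring-closing metathesis with the second-generation Grubbs catalyst would close C6=C7 with loss of ethene and come back to the route at 15.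

2. Step 2. Acid-promoted enolisation towards C2 may occur during the protodesilylation, with loss of the C2 configuration or β-elimination of water. The fallback removes silicon under neutral conditions: setting out from 6, ipso-iododesilylation with N-iodosuccinimide (MeCN, 0 °C) would give vinyl iodide F6, and radical reduction (Bu3SnH, AIBN, benzene, 80 °C) would replace iodine by hydrogen and come back to the route at 7.

3. Step 5. Competing 1,2-diboration, or no borylmetalation at all at the neopentyl-type alkene, may prevent formation of the geminal bis(boronate). The fallback builds it in two known stages: setting out from 10, cross-metathesis with vinylboronic acid pinacol ester (second-generation Grubbs catalyst, CH2Cl2, 40 °C) would give alkenylboronate F7, and copper-hydride-catalysed hydroboration with pinacolborane (CuCl, NaOt-Bu, bisphosphine ligand) would place the second boron on the carbon that already bears boron and come back to the route at 11.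

**Further compounds**
F1 | step 7 | 2-[(1R,2S,3R)-1-methyl-3-(propan-2-yl)-3-[(triethylsilyl)oxy]-2-{[(triethylsilyl)oxy]methyl}cyclopentyl]ethan-1-ol | OCC[C@@]1(C)CC[C@@](O[Si](CC)(CC)CC)(C(C)C)[C@@H]1CO[Si](CC)(CC)CC
F2 | step 7 | 2-[(1R,2S,3R)-1-methyl-3-(propan-2-yl)-3-[(triethylsilyl)oxy]-2-{[(triethylsilyl)oxy]methyl}cyclopentyl]acetaldehyde | O=CC[C@@]1(C)CC[C@@](O[Si](CC)(CC)CC)(C(C)C)[C@@H]1CO[Si](CC)(CC)CC
F3 | step 7 | triethyl{[(1R,2S,3R)-3-methyl-1-(propan-2-yl)-3-(prop-2-en-1-yl)-2-{[(triethylsilyl)oxy]methyl}cyclopentyl]oxy}silane | C=CC[C@@]1(C)CC[C@@](O[Si](CC)(CC)CC)(C(C)C)[C@@H]1CO[Si](CC)(CC)CC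
F4 | step 7 | (1R,2R,5R)-2-methyl-5-(propan-2-yl)-2-(prop-2-en-1-yl)-5-[(triethylsilyl)oxy]cyclopentane-1-carbaldehyde | C=CC[C@@]1(C)CC[C@@](O[Si](CC)(CC)CC)(C(C)C)[C@@H]1C=O
F5 | step 7 | (1S)-3-methyl-1-[(1S,2R,5R)-2-methyl-5-(propan-2-yl)-2-(prop-2-en-1-yl)-5-[(triethylsilyl)oxy]cyclopentyl]but-3-en-1-ol | C=CC[C@@]1(C)CC[C@@](O[Si](CC)(CC)CC)(C(C)C)[C@@H]1[C@@H](O)CC(C)=C
F6 | step 2 | (2S,3S)-2-(hydroxymethyl)-3-(1-iodoethenyl)-3-methylcyclopentan-1-one | C=C(I)[C@@]1(C)CCC(=O)[C@@H]1CO
F7 | step 5 | triethyl{[(1R,2S,3R)-3-methyl-1-(propan-2-yl)-3-[(E)-2-(4,4,5,5-tetramethyl-1,3,2-dioxaborolan-2-yl)ethenyl]-2-{[(triethylsilyl)oxy]methyl}cyclopentyl]oxy}silane | CC1(C)OB(OC1(C)C)/C=C/[C@@]2(C)CC[C@@](O[Si](CC)(CC)CC)(C(C)C)[C@@H]2CO[Si](CC)(CC)CC
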